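**Plan**

1. Retrosynthetic cuts, in order: the isovalerate acyl–O bond; the furan C2=C3 bond (seen at the 4,5-dihydrofuran level); the O1–C2 bond (an aroate ester); the C3–C4 bond (vinyl onto an epoxide carbon); the propargyl–prenyl C–C bond.
2. Enabling feature: in the furan ring, C2 carries O1 and the aryl group and is double-bonded to C3–H. C2 is therefore a masked aroate carbonyl carbon, O1–C5 is the alkoxy part of that ester, and C3 is the inner carbon of a vinyl group on C4.
3. Forward: the chain is joined by alkyne allylation, E-reduction, epoxidation and vinyl opening; the silylated gentisate is attached at the primary hydroxyl; the only ring is closed by a titanium alkylidene at C2=C3 and then dehydrogenated to the furan.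
4. Stereochemistry: the single stereocentre (R carbinol carbon) comes from a Sharpless epoxidation with D-(−)-diethyl tartrate and its C–O bond is never broken. The neighbouring centre made in the epoxide opening is lost on aromatisation.
5. End game: mild-acid removal of the alkyl triethylsilyl ether, isovaleroylation, then fluoride removal of the two aryl silyl ethers.

Key step: step 8

Assumption: the reduced titanium alkylidenes are drawn as Cl2Ti=CHR without their TMEDA ligand, since the exact ligand sphere of this reagent is not defined.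

**Route**

Step 1
Reactants: 1 propargyl alcohol (prop-2-yn-1-ol); 2 prenyl bromide (1-bromo-3-methylbut-2-ene)
Product: 3 6-methylhept-5-en-2-yn-1-ol
Conditions: CuI (10 mol %), K2CO3, Bu4NCl, DMF, rt
Reagents that add atoms: none
Why: Copper-catalysed alkyne allylation, in which the copper acetylide of 1 displaces bromide at the unhindered CH2 terminus of 2, should give the skipped enyne without protection of the hydroxyl.

Step 2
Reactants: 3 6-methylhept-5-en-2-yn-1-ol
Product: 4 (2E)-6-methylhepta-2,5-dien-1-ol
Conditions: NaAlH2(OCH2CH2OMe)2 (Red-Al), THF, 0 °C to rt; then H2O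
Reagents that add atoms: none
Why: Alkoxide-directed trans-hydroalumination of the propargylic alcohol followed by protonolysis is expected to give only the E-allylic alcohol, the isolated trisubstituted alkene being inert to the aluminium hydride.

Step 3
Reactants: 4 (2E)-6-methylhepta-2,5-dien-1-ol
Product: 5 [(2R,3R)-3-(3-methylbut-2-en-1-yl)oxiran-2-yl]methanol
Conditions: Ti(OiPr)4 (10 mol %), D-(−)-diethyl tartrate (12 mol %), t-BuOOH, 4 Å MS, CH2Cl2, −20 °C
Reagents that add atoms: tert-butyl hydroperoxide, CC(C)(C)OO
Why: Sharpless asymmetric epoxidation acts only on the allylic alcohol double bond, and with the D-(−)-tartrate ligand the titanium-bound peroxide should deliver oxygen to the face that gives the (2R,3R)-epoxide, which sets the carbinol carbon of the target as R.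

Step 4
Reactants: 5 [(2R,3R)-3-(3-methylbut-2-en-1-yl)oxiran-2-yl]methanol; 6 vinylmagnesium bromide
Product: 7 (2S,3R)-2-ethenyl-6-methylhept-5-ene-1,3-diol
Conditions: CH2=CHMgBr (3 equiv), CuI (10 mol %), THF, −30 to 0 °C; then aq. NH4Cl
Reagents that add atoms: none
Why: Copper-catalysed Grignard opening of a trans-2,3-epoxy alcohol with an alkyl group at C3 takes place mainly at C2 by SN2 attack with inversion, so C3 should keep its C–O bond and R configuration while C2 becomes S, and the minor 1,2-diol from C3 attack can be removed by chromatography or NaIO4 cleavage.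

Step 5
Reactants: 8 2,5-dihydroxybenzoic acid
Product: 10 2,5-bis(tert-butyldimethylsilyloxy)benzoic acid, via tris-silyl ester 9 (not isolated)
Conditions: TBSCl (3.5 equiv), imidazole, DMF, rt; then AcOH/THF/H2O, rt
Reagents that add atoms: tert-butyldimethylsilyl chloride, CC(C)(C)[Si](C)(C)Cl
Why: Exhaustive imidazole-mediated silylation followed by hydrolysis of the silyl ester, which is far more labile than an aryl silyl ether in aqueous acetic acid, should free the carboxylic acid with both phenols still masked.

Step 6
Reactants: 7 (2S,3R)-2-ethenyl-6-methylhept-5-ene-1,3-diol; 10 2,5-bis(tert-butyldimethylsilyloxy)benzoic acid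
Product: 11 (2S,3R)-2-ethenyl-3-hydroxy-6-methylhept-5-en-1-yl 2,5-bis(tert-butyldimethylsilyloxy)benzoate
Conditions: DCC, DMAP (cat.), CH2Cl2, 0 °C
Reagents that add atoms: none
Why: Steglich esterification should acylate the primary hydroxyl selectively because the ortho-substituted acylpyridinium intermediate reacts much more slowly with the more hindered secondary hydroxyl.

Step 7
Reactants: 11 (2S,3R)-2-ethenyl-3-hydroxy-6-methylhept-5-en-1-yl 2,5-bis(tert-butyldimethylsilyloxy)benzoate
Product: 12 (2S,3R)-2-ethenyl-6-methyl-3-(triethylsilyloxy)hept-5-en-1-yl 2,5-bis(tert-butyldimethylsilyloxy)benzoate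
Conditions: TESCl, imidazole, DMAP (cat.), CH2Cl2, 0 °C to rt
Reagents that add atoms: chlorotriethylsilane, CC[Si](CC)(CC)Cl
Why: Imidazole-mediated silylation of the secondary alcohol is routine and installs an alkyl triethylsilyl ether that mild acid can later remove in the presence of the aryl tert-butyldimethylsilyl ethers.

Step 8
Reactants: 12 (2S,3R)-2-ethenyl-6-methyl-3-(triethylsilyloxy)hept-5-en-1-yl 2,5-bis(tert-butyldimethylsilyloxy)benzoate
Product: 14 (4S)-2-[2,5-bis(tert-butyldimethylsilyloxy)phenyl]-4-[(1R)-4-methyl-1-(triethylsilyloxy)pent-3-en-1-yl]-4,5-dihydrofuran (target furan numbering), via titanium alkylidene 13 (not isolated)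
Conditions: TiCl4, TMEDA, Zn, PbCl2 (cat.), CH3CHBr2, THF/CH2Cl2, 0 °C then 65 °C; quench with Et3N and aq. K2CO3
Reagents that add atoms: none
Why: The reduced titanium ethylidene formed from TiCl4, TMEDA, Zn, catalytic PbCl2 and CH3CHBr2 should exchange with the monosubstituted vinyl group, releasing propene and placing titanium on the future C3 (13); this alkylidene then adds across the ester C=O in a [2+2] manner and the oxatitanacyclobutane collapses to the C2=C3 enol ether and an oxotitanium species. If the ester is ethylidenated first, the acyclic enol ether so formed is closed by the same reagent through alkene–enol ether metathesis to the same product. The closest known reaction type is the titanium alkylidene-mediated cyclisation of olefinic esters to cyclic enol ethers, a carbonyl–olefin metathesis. The five-membered ring closes in 5-exo-trig fashion onto the carbonyl carbon, with O1–C2 already present as the ester C–O bond so that only C2–C3 has to form. No stereocentre is created: the silyloxy-bearing centre is a spectator and the C4 centre is carried through unchanged. The step needs the terminal vinyl group to react in preference to the trisubstituted prenyl alkene, which sterics secure, and a single carbonyl target, which the silyl protection of every hydroxyl guarantees.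

Step 9
Reactants: 14 (4S)-2-[2,5-bis(tert-butyldimethylsilyloxy)phenyl]-4-[(1R)-4-methyl-1-(triethylsilyloxy)pent-3-en-1-yl]-4,5-dihydrofuran
Product: 15 2-[2,5-bis(tert-butyldimethylsilyloxy)phenyl]-4-[(1R)-4-methyl-1-(triethylsilyloxy)pent-3-en-1-yl]furan
Conditions: DDQ (1.05 equiv), NaHCO3, toluene, 0 °C to rt
Reagents that add atoms: none
Why: DDQ dehydrogenation by hydride abstraction from the tertiary allylic C4–H gives an oxygen- and aryl-stabilised cation that should lose a C5 proton to the aromatic furan, the buffer and the near-stoichiometric oxidant sparing the silyl ethers, the prenyl group and the carbinol stereocentre.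

Step 10
Reactants: 15 2-[2,5-bis(tert-butyldimethylsilyloxy)phenyl]-4-[(1R)-4-methyl-1-(triethylsilyloxy)pent-3-en-1-yl]furan
Product: 16 (1R)-1-{5-[2,5-bis(tert-butyldimethylsilyloxy)phenyl]furan-3-yl}-4-methylpent-3-en-1-ol
Conditions: PPTS (cat.), MeOH/CH2Cl2, 0 °C
Reagents that add atoms: none
Why: Acid-catalysed methanolysis cleaves an alkyl triethylsilyl ether far faster than aryl tert-butyldimethylsilyl ethers, and the weak acid at 0 °C should not ionise the furylic C–O bond, so the R configuration is kept.

Step 11
Reactants: 16 (1R)-1-{5-[2,5-bis(tert-butyldimethylsilyloxy)phenyl]furan-3-yl}-4-methylpent-3-en-1-ol; 17 isovaleryl chloride (3-methylbutanoyl chloride)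
Product: 18 (1R)-1-{5-[2,5-bis(tert-butyldimethylsilyloxy)phenyl]furan-3-yl}-4-methylpent-3-en-1-yl 3-methylbutanoate
Conditions: pyridine, DMAP (cat.), CH2Cl2, 0 °C
Reagents that add atoms: none
Why: DMAP-catalysed acylation of the secondary alcohol with the acid chloride involves only the O–H bond, so the ester should form with retention at the carbinol carbon.

Step 12
Reactants: 18 (1R)-1-{5-[2,5-bis(tert-butyldimethylsilyloxy)phenyl]furan-3-yl}-4-methylpent-3-en-1-yl 3-methylbutanoate
Product: 19 (1R)-1-[5-(2,5-dihydroxyphenyl)furan-3-yl]-4-methylpent-3-en-1-yl 3-methylbutanoate (CNP0296263.1)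
Conditions: HF·pyridine, pyridine, THF, 0 °C to rt, under argon
Reagents that add atoms: none
Why: Fluoride-mediated cleavage of the aryl silyl ethers under buffered non-basic conditions should leave the furylic isovalerate, the furan and the alkene untouched and give the hydroquinone, which is kept under argon to avoid oxidation to the quinone.

**Compound list**

1 | propargyl alcohol (prop-2-yn-1-ol) | C#CCO | starting material
2 | prenyl bromide (1-bromo-3-methylbut-2-ene) | CC(C)=CCBr | starting material
3 | 6-methylhept-5-en-2-yn-1-ol | CC(C)=CCC#CCO | intermediate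
4 | (2E)-6-methylhepta-2,5-dien-1-ol | CC(C)=CC/C=C/CO | intermediate
5 | [(2R,3R)-3-(3-methylbut-2-en-1-yl)oxiran-2-yl]methanol | CC(C)=CC[C@H]1O[C@@H]1CO | intermediate
6 | vinylmagnesium bromide | C=C[Mg]Br | starting material
7 | (2S,3R)-2-ethenyl-6-methylhept-5-ene-1,3-diol | CC(C)=CC[C@@H](O)[C@@H](C=C)CO | intermediate
8 | 2,5-dihydroxybenzoic acid | OC(=O)c1cc(O)ccc1O | starting material
9 | tert-butyldimethylsilyl 2,5-bis(tert-butyldimethylsilyloxy)benzoate (formed in the flask) | CC(C)(C)[Si](C)(C)OC(=O)c1cc(O[Si](C)(C)C(C)(C)C)ccc1O[Si](C)(C)C(C)(C)C | intermediate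
10 | 2,5-bis(tert-butyldimethylsilyloxy)benzoic acid | OC(=O)c1cc(O[Si](C)(C)C(C)(C)C)ccc1O[Si](C)(C)C(C)(C)C | intermediate
11 | (2S,3R)-2-ethenyl-3-hydroxy-6-methylhept-5-en-1-yl 2,5-bis(tert-butyldimethylsilyloxy)benzoate | CC(C)=CC[C@@H](O)[C@@H](C=C)COC(=O)c1cc(O[Si](C)(C)C(C)(C)C)ccc1O[Si](C)(C)C(C)(C)C | intermediate
12 | (2S,3R)-2-ethenyl-6-methyl-3-(triethylsilyloxy)hept-5-en-1-yl 2,5-bis(tert-butyldimethylsilyloxy)benzoate | CC(C)=CC[C@@H](O[Si](CC)(CC)CC)[C@@H](C=C)COC(=O)c1cc(O[Si](C)(C)C(C)(C)C)ccc1O[Si](C)(C)C(C)(C)C | intermediate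
13 | dichlorotitanium alkylidene of 12, Ti=CH in place of the vinyl CH=CH2 (formed in the flask) | CC(C)=CC[C@@H](O[Si](CC)(CC)CC)[C@@H](C=[Ti](Cl)Cl)COC(=O)c1cc(O[Si](C)(C)C(C)(C)C)ccc1O[Si](C)(C)C(C)(C)C | intermediate
14 | (4S)-2-[2,5-bis(tert-butyldimethylsilyloxy)phenyl]-4-[(1R)-4-methyl-1-(triethylsilyloxy)pent-3-en-1-yl]-4,5-dihydrofuran | CC(C)=CC[C@@H](O[Si](CC)(CC)CC)[C@@H]1COC(c2cc(O[Si](C)(C)C(C)(C)C)ccc2O[Si](C)(C)C(C)(C)C)=C1 | intermediate
15 | 2-[2,5-bis(tert-butyldimethylsilyloxy)phenyl]-4-[(1R)-4-methyl-1-(triethylsilyloxy)pent-3-en-1-yl]furan | CC(C)=CC[C@@H](O[Si](CC)(CC)CC)c1coc(-c2cc(O[Si](C)(C)C(C)(C)C)ccc2O[Si](C)(C)C(C)(C)C)c1 | intermediate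
16 | (1R)-1-{5-[2,5-bis(tert-butyldimethylsilyloxy)phenyl]furan-3-yl}-4-methylpent-3-en-1-ol | CC(C)=CC[C@@H](O)c1coc(-c2cc(O[Si](C)(C)C(C)(C)C)ccc2O[Si](C)(C)C(C)(C)C)c1 | intermediate
17 | isovaleryl chloride (3-methylbutanoyl chloride) | CC(C)CC(=O)Cl | starting material
18 | (1R)-1-{5-[2,5-bis(tert-butyldimethylsilyloxy)phenyl]furan-3-yl}-4-methylpent-3-en-1-yl 3-methylbutanoate | CC(C)=CC[C@@H](OC(=O)CC(C)C)c1coc(-c2cc(O[Si](C)(C)C(C)(C)C)ccc2O[Si](C)(C)C(C)(C)C)c1 | intermediate
19 | (1R)-1-[5-(2,5-dihydroxyphenyl)furan-3-yl]-4-methylpent-3-en-1-yl 3-methylbutanoate | CC(C)=CC[C@@H](OC(=O)CC(C)C)c1coc(-c2cc(O)ccc2O)c1 | target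

**Step count and risks**

Total step count: 12. Longest linear sequence: 11 steps (steps 1 to 4 and 6 to 12, from propargyl alcohol 1); step 5 is a one-step side branch.

Steps most likely to fail:

Step 8. The one-pot closure may stall after ethylidenation of the ester, or the ortho-silyloxy aroate may react too slowly with the alkylidene, so that reagent decomposition or loss of the triethylsilyl ether in the Lewis-acidic medium competes. The fallback separates the two events and sets out from 12. Methylenation of the ester carbonyl with Cp2TiMe2 in toluene at 70 °C should give the aryl vinyl ether (2S,3R)-2-ethenyl-6-methyl-3-(triethylsilyloxy)hept-5-en-1-yl 1-[2,5-bis(tert-butyldimethylsilyloxy)phenyl]ethenyl ether F1. Ring-closing metathesis of this diene with the second-generation Grubbs catalyst (H2IMes)(PCy3)Cl2Ru=CHPh in toluene at 70 °C, with loss of ethene, would close the same C2=C3 bond and come back to the route at 14.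

Step 9. The quinone may over-oxidise the electron-rich aryl furan, abstract hydride at the silyloxy-bearing carbon, or the intermediate cation may lose the exocyclic proton, which would erode the configuration of the carbinol centre. The fallback replaces hydride abstraction by an addition–elimination sequence and sets out from 14. Methoxyselenenylation of the enol ether with PhSeCl and Et3N in CH2Cl2/MeOH at −78 °C should give 2-[2,5-bis(tert-butyldimethylsilyloxy)phenyl]-2-methoxy-4-[(1R)-4-methyl-1-(triethylsilyloxy)pent-3-en-1-yl]-3-(phenylselanyl)oxolane F2, with selenium trans to the C4 substituent. Oxidation with H2O2 and pyridine at 0 °C would form the corresponding selenoxide F3. Its syn-elimination towards the cis C4–H should give 2-[2,5-bis(tert-butyldimethylsilyloxy)phenyl]-2-methoxy-4-[(1R)-4-methyl-1-(triethylsilyloxy)pent-3-en-1-yl]-2,5-dihydrofuran F4. A trace of PPTS in CH2Cl2 would then expel methanol from this acetal and come back to the route at 15.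

Step 12. The furylic ester may be lost by ionisation or acyl cleavage during fluoride treatment, and the liberated hydroquinone may oxidise in the desilylation medium. The fallback moves the desilylation ahead of the ester and sets out from 16. HF·pyridine in THF/pyridine under argon should give the triol (1R)-1-[5-(2,5-dihydroxyphenyl)furan-3-yl]-4-methylpent-3-en-1-ol F5. Immediate exhaustive acylation with excess 17, pyridine and DMAP would give the tris-ester 2-{4-[(1R)-4-methyl-1-(3-methylbutanoyloxy)pent-3-en-1-yl]furan-2-yl}-1,4-phenylene bis(3-methylbutanoate) F6. Selective hydrazinolysis of the two much more reactive aryl esters with hydrazine acetate in DMF at 0 °C would leave the alkyl ester and arrive at 19.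

**Further compounds**

F1 | step 8 | (2S,3R)-2-ethenyl-6-methyl-3-(triethylsilyloxy)hept-5-en-1-yl 1-[2,5-bis(tert-butyldimethylsilyloxy)phenyl]ethenyl ether | CC(C)=CC[C@@H](O[Si](CC)(CC)CC)[C@@H](C=C)COC(=C)c1cc(O[Si](C)(C)C(C)(C)C)ccc1O[Si](C)(C)C(C)(C)C
F2 | step 9 | 2-[2,5-bis(tert-butyldimethylsilyloxy)phenyl]-2-methoxy-4-[(1R)-4-methyl-1-(triethylsilyloxy)pent-3-en-1-yl]-3-(phenylselanyl)oxolane, C4 as in 14, mixture at C2 | CC(C)=CC[C@@H](O[Si](CC)(CC)CC)[C@@H]1COC(OC)(c2cc(O[Si](C)(C)C(C)(C)C)ccc2O[Si](C)(C)C(C)(C)C)C1[Se]c1ccccc1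
F3 | step 9 | selenoxide of F2, 3-(benzeneseleninyl) analogue | CC(C)=CC[C@@H](O[Si](CC)(CC)CC)[C@@H]1COC(OC)(c2cc(O[Si](C)(C)C(C)(C)C)ccc2O[Si](C)(C)C(C)(C)C)C1[Se](=O)c1ccccc1
F4 | step 9 | 2-[2,5-bis(tert-butyldimethylsilyloxy)phenyl]-2-methoxy-4-[(1R)-4-methyl-1-(triethylsilyloxy)pent-3-en-1-yl]-2,5-dihydrofuran, mixture at C2 | CC(C)=CC[C@@H](O[Si](CC)(CC)CC)C1=CC(OC)(c2cc(O[Si](C)(C)C(C)(C)C)ccc2O[Si](C)(C)C(C)(C)C)OC1
F5 | step 12 | (1R)-1-[5-(2,5-dihydroxyphenyl)furan-3-yl]-4-methylpent-3-en-1-ol | CC(C)=CC[C@@H](O)c1coc(-c2cc(O)ccc2O)c1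
F6 | step 12 | 2-{4-[(1R)-4-methyl-1-(3-methylbutanoyloxy)pent-3-en-1-yl]furan-2-yl}-1,4-phenylene bis(3-methylbutanoate) | CC(C)=CC[C@@H](OC(=O)CC(C)C)c1coc(-c2cc(OC(=O)CC(C)C)ccc2OC(=O)CC(C)C)c1
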